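**Retrosynthetic overview**
1. Target 24 ⇐ Markovnikov hydration of the C9 ethynyl carbinol 23; its 7,8-dimethyl enone ⇐ spiro ketone 16 by dehydrogenation, conjugate methyl addition/enolate methylation and a second dehydrogenation.
2. 16 ⇐ cyclopent-2-enol 12 by hydroxyl-directed epoxidation, then 5-exo opening of the epoxide by the side-chain tertiary alcohol, which closes the tetrahydrofuran ring and sets C5 and C9 together; the directing carbinol (later the C6 ketone) ⇐ CBS reduction of enynone 11.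
3. 11 ⇐ Stork–Danheiser alkynylation of vinylogous ester 9 ⇐ 2-alkylcyclopentane-1,3-dione 8.
4. Key C–C bond (C4–C5 of the target): intermolecular Knoevenagel-type aldol condensation of cyclopentane-1,3-dione 6 with aldehyde 5, reduced in the same flask.
5. 5 ⇐ natural phytol 1 by Sharpless epoxidation (sets C2) and hydride opening; ring order: the carbocycle is bought in as 6, the tetrahydrofuran ring is closed in step 10.

Assumption: the SMILES is read literally as (2S,5R,9S) with a (4R,8R) side chain (C2 is the mirror image of C2 of natural tocopherol, hence L-(+)-tartrate in step 1); spiro compounds are numbered as in the target (O1, C2, C5 spiro, C6 carbonyl carbon, C9 carbinol carbon).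

**Step 1**
Reactants: 1 (2E,7R,11R)-phytol
Product: 2 (2S,3S)-2,3-epoxyphytol
Conditions: Ti(OiPr)4 (10 mol %), diisopropyl L-(+)-tartrate (12 mol %), t-BuOOH, 4 Å molecular sieves, CH2Cl2, −20 °C
Reagents that add atoms: tert-butyl hydroperoxide, CC(C)(C)OO
Why: Sharpless asymmetric epoxidation of an E-trisubstituted allylic alcohol, where the L-(+)-tartrate catalyst gives the (2S,3S)-epoxide as it does with geraniol, so the future C2 ether carbon is set by the reagent while 7R and 11R come from natural phytol.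

**Step 2**
Reactants: 2 (2S,3S)-2,3-epoxyphytol
Product: 3 (3S,7R,11R)-3,7,11,15-tetramethylhexadecane-1,3-diol
Conditions: NaAlH2(OCH2CH2OMe)2, THF, 0 °C → rt
Reagents that add atoms: none
Why: Regioselective reductive opening of a 2,3-epoxy alcohol, in which the aluminate bound to the C1 oxygen delivers hydride to C2 so that the C3–O bond and its configuration are untouched.

**Step 3**
Reactants: 3 (3S,7R,11R)-3,7,11,15-tetramethylhexadecane-1,3-diol
Product: 4 (3S,7R,11R)-3,7,11,15-tetramethyl-1,3-bis(triethylsilyloxy)hexadecane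
Conditions: Et3SiOTf, 2,6-lutidine, CH2Cl2, −78 → 0 °C
Reagents that add atoms: triethylsilyl triflate, CC[Si](CC)(CC)OS(=O)(=O)C(F)(F)F
Why: Silyl ether formation with a silyl triflate, which is reactive enough to cap the hindered tertiary alcohol as well as the primary one.

**Step 4**
Reactants: 4 (3S,7R,11R)-3,7,11,15-tetramethyl-1,3-bis(triethylsilyloxy)hexadecane
Product: 5 (3S,7R,11R)-3,7,11,15-tetramethyl-3-(triethylsilyloxy)hexadecanal
Conditions: (COCl)2, DMSO, CH2Cl2, −78 → −30 °C; then Et3N, → 0 °C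
Reagents that add atoms: none
Why: Swern oxidation applied directly to a primary triethylsilyl ether, which is cleaved and oxidised in one operation while the hindered tertiary silyl ether survives, and the β-carbon is quaternary so nothing can epimerise or eliminate.

**Step 5**
Reactants: 5 (3S,7R,11R)-3,7,11,15-tetramethyl-3-(triethylsilyloxy)hexadecanal; 6 cyclopentane-1,3-dione
Product: 8 2-[(3S,7R,11R)-3,7,11,15-tetramethyl-3-(triethylsilyloxy)hexadecyl]cyclopentane-1,3-dione, via alkylidene dione 7 (not isolated)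
Conditions: L-proline (20 mol %), diethyl 2,6-dimethyl-1,4-dihydropyridine-3,5-dicarboxylate (1.1 equiv), CH2Cl2, rt
Reagents that add atoms: none
Why: The fragment-joining step is a proline-catalysed intermolecular Knoevenagel-type aldol condensation of the dione enol with the aldehyde, and the electrophilic alkylidene dione is reduced at once by Hantzsch-ester transfer hydrogenation (reductive alkylation), which prevents bis-addition and creates no stereocentre.

**Step 6**
Reactants: 8 2-[(3S,7R,11R)-3,7,11,15-tetramethyl-3-(triethylsilyloxy)hexadecyl]cyclopentane-1,3-dione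
Product: 9 3-methoxy-2-[(3S,7R,11R)-3,7,11,15-tetramethyl-3-(triethylsilyloxy)hexadecyl]cyclopent-2-en-1-one
Conditions: Me3SiCHN2, MeOH/toluene, 0 °C → rt
Reagents that add atoms: (trimethylsilyl)diazomethane, C[Si](C)(C)C=[N+]=[N-]
Why: O-Methylation of a vinylogous acid under neutral conditions that spare the silyl ether, and the symmetric dione can give only one vinylogous ester.

**Step 7**
Reactants: 9 3-methoxy-2-[(3S,7R,11R)-3,7,11,15-tetramethyl-3-(triethylsilyloxy)hexadecyl]cyclopent-2-en-1-one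
Product: 11 2-[(3S,7R,11R)-3,7,11,15-tetramethyl-3-(triethylsilyloxy)hexadecyl]-3-[(trimethylsilyl)ethynyl]cyclopent-2-en-1-one, via lithium alkoxide 10 (not isolated)
Conditions: Me3SiC≡CH, n-BuLi, THF, −78 °C; then 9, −78 → 0 °C; then 1 M HCl, THF, 0 °C, 15 min
Reagents that add atoms: lithium (trimethylsilyl)acetylide, [Li]C#C[Si](C)(C)C; water, O
Why: Stork–Danheiser sequence in which 1,2-addition of the acetylide to the vinylogous ester is followed by acid-induced loss of water and hydrolysis of the enol ether, transposing the carbonyl and placing the masked acetyl group on the future C9 while the brief cold acid leaves the tertiary silyl ether intact.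

**Step 8**
Reactants: 11 2-[(3S,7R,11R)-3,7,11,15-tetramethyl-3-(triethylsilyloxy)hexadecyl]-3-[(trimethylsilyl)ethynyl]cyclopent-2-en-1-one
Product: 12 (1R)-2-[(3S,7R,11R)-3,7,11,15-tetramethyl-3-(triethylsilyloxy)hexadecyl]-3-[(trimethylsilyl)ethynyl]cyclopent-2-en-1-ol
Conditions: (S)-1-methyl-3,3-diphenyltetrahydro-1H,3H-pyrrolo[1,2-c][1,3,2]oxazaborole (20 mol %), catecholborane, toluene, −78 °C
Reagents that add atoms: none
Why: Corey–Bakshi–Shibata reduction in which the α-substituted alkenyl carbon acts as the large group and the ring CH2 as the small one, so the (S)-oxazaborolidine gives the (1R)-allylic alcohol by 1,2-reduction under reagent control, and this carbinol later steers C5 and C9.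

**Step 9**
Reactants: 12 (1R)-2-[(3S,7R,11R)-3,7,11,15-tetramethyl-3-(triethylsilyloxy)hexadecyl]-3-[(trimethylsilyl)ethynyl]cyclopent-2-en-1-ol
Product: 13 (1R,2R,5R)-1-[(3S,7R,11R)-3,7,11,15-tetramethyl-3-(triethylsilyloxy)hexadecyl]-5-[(trimethylsilyl)ethynyl]-6-oxabicyclo[3.1.0]hexan-2-ol (epoxide cis to the hydroxyl)
Conditions: VO(acac)2 (5 mol %), t-BuOOH, CH2Cl2, 0 °C → rt
Reagents that add atoms: tert-butyl hydroperoxide, CC(C)(C)OO
Why: Vanadium-catalysed hydroxyl-directed epoxidation of a cyclic allylic alcohol, which delivers oxygen to the alkene face syn to the hydroxyl and leaves the silyl alkyne untouched.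

**Step 10**
Reactants: 13 (1R,2R,5R)-1-[(3S,7R,11R)-3,7,11,15-tetramethyl-3-(triethylsilyloxy)hexadecyl]-5-[(trimethylsilyl)ethynyl]-6-oxabicyclo[3.1.0]hexan-2-ol
Product: 15 (2S,5S,6R,9R)-2-methyl-2-[(4R,8R)-4,8,12-trimethyltridecyl]-9-[(trimethylsilyl)ethynyl]-1-oxaspiro[4.4]nonane-6,9-diol, via epoxy diol 14 (not isolated)
Conditions: HF·pyridine, pyridine, THF, 0 °C → rt; aqueous work-up; then camphorsulfonic acid (10 mol %), CH2Cl2, 0 °C → rt
Reagents that add atoms: none
Why: After fluoride desilylation the tertiary alcohol opens the epoxide intramolecularly in a 5-exo, SN2-like spiroetherification at the ring carbon that carries the tether, attacking anti to the epoxide oxygen, so the new C5–O1 bond is trans to the C9 hydroxyl left by the epoxide and both ring stereocentres follow from the C6 carbinol (any diastereomer from imperfect ee in step 8 is removed here by chromatography).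

**Step 11**
Reactants: 15 (2S,5S,6R,9R)-2-methyl-2-[(4R,8R)-4,8,12-trimethyltridecyl]-9-[(trimethylsilyl)ethynyl]-1-oxaspiro[4.4]nonane-6,9-diol
Product: 16 (2S,5R,9R)-9-hydroxy-2-methyl-2-[(4R,8R)-4,8,12-trimethyltridecyl]-9-[(trimethylsilyl)ethynyl]-1-oxaspiro[4.4]nonan-6-one
Conditions: Dess–Martin periodinane, CH2Cl2, 0 °C → rt
Reagents that add atoms: none
Why: Dess–Martin oxidation of the only secondary alcohol, which removes the C6 control centre once it has done its work and cannot touch the tertiary C9 carbinol or the quaternary C5.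

**Step 12**
Reactants: 16 (2S,5R,9R)-9-hydroxy-2-methyl-2-[(4R,8R)-4,8,12-trimethyltridecyl]-9-[(trimethylsilyl)ethynyl]-1-oxaspiro[4.4]nonan-6-one
Product: 18 (2S,5R,9R)-2-methyl-2-[(4R,8R)-4,8,12-trimethyltridecyl]-9-[(trimethylsilyl)ethynyl]-9-(trimethylsilyloxy)-1-oxaspiro[4.4]non-7-en-6-one, via bis-silyl enol ether 17 (not isolated)
Conditions: Me3SiOTf (2.5 equiv), Et3N, CH2Cl2, 0 °C; then Pd(OAc)2 (1.05 equiv), MeCN, rt
Reagents that add atoms: trimethylsilyl triflate, C[Si](C)(C)OS(=O)(=O)C(F)(F)F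
Why: Soft enolisation can occur only toward C7 because C5 is quaternary, the same reagent caps the tertiary hydroxyl against retro-aldol cleavage, and Saegusa–Ito dehydrogenation of the silyl enol ether then gives the enone.

**Step 13**
Reactants: 18 (2S,5R,9R)-2-methyl-2-[(4R,8R)-4,8,12-trimethyltridecyl]-9-[(trimethylsilyl)ethynyl]-9-(trimethylsilyloxy)-1-oxaspiro[4.4]non-7-en-6-one
Product: 20 (2S,5R,7R,8R,9R)-2,7,8-trimethyl-2-[(4R,8R)-4,8,12-trimethyltridecyl]-9-[(trimethylsilyl)ethynyl]-9-(trimethylsilyloxy)-1-oxaspiro[4.4]nonan-6-one (7,8-trans, expected major isomer), via lithium enolate 19 (not isolated)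
Conditions: Me2CuLi (from CuI, 2 MeLi), Et2O, −78 → −40 °C; then MeI, HMPA, −40 → 0 °C
Reagents that add atoms: lithium dimethylcuprate, [Li+].C[Cu-]C; iodomethane, CI
Why: Gilman conjugate addition followed by C-methylation of the regiodefined enolate (vicinal difunctionalisation of an enone), where the cuprate should add to C8 anti to the C9 silyloxy group and MeI to C7 anti to the new methyl, but both centres become sp2 in step 14 so their configuration is immaterial.

**Step 14**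
Reactants: 20 (2S,5R,7R,8R,9R)-2,7,8-trimethyl-2-[(4R,8R)-4,8,12-trimethyltridecyl]-9-[(trimethylsilyl)ethynyl]-9-(trimethylsilyloxy)-1-oxaspiro[4.4]nonan-6-one
Product: 22 (2S,5R,9R)-2,7,8-trimethyl-2-[(4R,8R)-4,8,12-trimethyltridecyl]-9-[(trimethylsilyl)ethynyl]-9-(trimethylsilyloxy)-1-oxaspiro[4.4]non-7-en-6-one, via silyl enol ether 21 (not isolated)
Conditions: Me3SiOTf, Et3N, CH2Cl2, rt; then Pd(OAc)2 (1.1 equiv), MeCN, 40 °C
Reagents that add atoms: none
Why: Second Saegusa–Ito oxidation, in which the ketone can enolise only at C7 and β-hydride loss from C8 gives the conjugated tetrasubstituted 7,8-dimethyl enone, the thermodynamically preferred alkene isomer.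

**Step 15**
Reactants: 22 (2S,5R,9R)-2,7,8-trimethyl-2-[(4R,8R)-4,8,12-trimethyltridecyl]-9-[(trimethylsilyl)ethynyl]-9-(trimethylsilyloxy)-1-oxaspiro[4.4]non-7-en-6-one
Product: 23 (2S,5R,9S)-9-ethynyl-9-hydroxy-2,7,8-trimethyl-2-[(4R,8R)-4,8,12-trimethyltridecyl]-1-oxaspiro[4.4]non-7-en-6-one
Conditions: Bu4NF, AcOH, THF, 0 °C
Reagents that add atoms: none
Why: Fluoride-mediated desilylation removes both the O-silyl and the alkynyl C-silyl group, and the acetic acid buffer keeps the medium from becoming basic enough for retro-aldol cleavage of the β-hydroxy ketone (the descriptor at C9 changes only because the ligand priorities change).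

**Step 16**
Reactants: 23 (2S,5R,9S)-9-ethynyl-9-hydroxy-2,7,8-trimethyl-2-[(4R,8R)-4,8,12-trimethyltridecyl]-1-oxaspiro[4.4]non-7-en-6-one
Product: 24 alpha-tocospiro A
Conditions: Hg(OTf)2 (5 mol %), H2O (3 equiv), MeCN, rt
Reagents that add atoms: water, O
Why: Mercury-catalysed Markovnikov hydration of a terminal alkyne, the classical conversion of an ethynyl carbinol into an α-hydroxy methyl ketone, which touches no stereocentre.

**Compound list**
1 | (2E,7R,11R)-3,7,11,15-tetramethylhexadec-2-en-1-ol (natural phytol) | OC/C=C(\C)CCC[C@H](C)CCC[C@H](C)CCCC(C)C | starting material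
2 | [(2S,3S)-3-methyl-3-[(4R,8R)-4,8,12-trimethyltridecyl]oxiran-2-yl]methanol | OC[C@@H]1O[C@@]1(C)CCC[C@H](C)CCC[C@H](C)CCCC(C)C | intermediate
3 | (3S,7R,11R)-3,7,11,15-tetramethylhexadecane-1,3-diol | OCC[C@@](C)(O)CCC[C@H](C)CCC[C@H](C)CCCC(C)C | intermediate
4 | (3S,7R,11R)-3,7,11,15-tetramethyl-1,3-bis(triethylsilyloxy)hexadecane | CC[Si](CC)(CC)OCC[C@@](C)(O[Si](CC)(CC)CC)CCC[C@H](C)CCC[C@H](C)CCCC(C)C | intermediate
5 | (3S,7R,11R)-3,7,11,15-tetramethyl-3-(triethylsilyloxy)hexadecanal | O=CC[C@@](C)(O[Si](CC)(CC)CC)CCC[C@H](C)CCC[C@H](C)CCCC(C)C | intermediate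
6 | cyclopentane-1,3-dione | O=C1CCC(=O)C1 | starting material
7 | 2-[(3S,7R,11R)-3,7,11,15-tetramethyl-3-(triethylsilyloxy)hexadecylidene]cyclopentane-1,3-dione | O=C1CCC(=O)C1=CC[C@@](C)(O[Si](CC)(CC)CC)CCC[C@H](C)CCC[C@H](C)CCCC(C)C | intermediate
8 | 2-[(3S,7R,11R)-3,7,11,15-tetramethyl-3-(triethylsilyloxy)hexadecyl]cyclopentane-1,3-dione | O=C1CCC(=O)C1CC[C@@](C)(O[Si](CC)(CC)CC)CCC[C@H](C)CCC[C@H](C)CCCC(C)C | intermediate
9 | 3-methoxy-2-[(3S,7R,11R)-3,7,11,15-tetramethyl-3-(triethylsilyloxy)hexadecyl]cyclopent-2-en-1-one | COC1=C(CC[C@@](C)(O[Si](CC)(CC)CC)CCC[C@H](C)CCC[C@H](C)CCCC(C)C)C(=O)CC1 | intermediate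
10 | lithium 3-methoxy-2-[(3S,7R,11R)-3,7,11,15-tetramethyl-3-(triethylsilyloxy)hexadecyl]-1-[(trimethylsilyl)ethynyl]cyclopent-2-en-1-olate (both C1 epimers) | [Li+].COC1=C(CC[C@@](C)(O[Si](CC)(CC)CC)CCC[C@H](C)CCC[C@H](C)CCCC(C)C)C([O-])(C#C[Si](C)(C)C)CC1 | intermediate
11 | 2-[(3S,7R,11R)-3,7,11,15-tetramethyl-3-(triethylsilyloxy)hexadecyl]-3-[(trimethylsilyl)ethynyl]cyclopent-2-en-1-one | O=C1CCC(C#C[Si](C)(C)C)=C1CC[C@@](C)(O[Si](CC)(CC)CC)CCC[C@H](C)CCC[C@H](C)CCCC(C)C | intermediate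
12 | (1R)-2-[(3S,7R,11R)-3,7,11,15-tetramethyl-3-(triethylsilyloxy)hexadecyl]-3-[(trimethylsilyl)ethynyl]cyclopent-2-en-1-ol | C[Si](C)(C)C#CC1=C(CC[C@@](C)(O[Si](CC)(CC)CC)CCC[C@H](C)CCC[C@H](C)CCCC(C)C)[C@H](O)CC1 | intermediate
13 | (1R,2R,5R)-1-[(3S,7R,11R)-3,7,11,15-tetramethyl-3-(triethylsilyloxy)hexadecyl]-5-[(trimethylsilyl)ethynyl]-6-oxabicyclo[3.1.0]hexan-2-ol | C[Si](C)(C)C#C[C@]13CC[C@@H](O)[C@@]1(CC[C@@](C)(O[Si](CC)(CC)CC)CCC[C@H](C)CCC[C@H](C)CCCC(C)C)O3 | intermediate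
14 | (1R,2R,5R)-1-[(3S,7R,11R)-3-hydroxy-3,7,11,15-tetramethylhexadecyl]-5-[(trimethylsilyl)ethynyl]-6-oxabicyclo[3.1.0]hexan-2-ol | C[Si](C)(C)C#C[C@]13CC[C@@H](O)[C@@]1(CC[C@@](C)(O)CCC[C@H](C)CCC[C@H](C)CCCC(C)C)O3 | intermediate
15 | (2S,5S,6R,9R)-2-methyl-2-[(4R,8R)-4,8,12-trimethyltridecyl]-9-[(trimethylsilyl)ethynyl]-1-oxaspiro[4.4]nonane-6,9-diol | C[Si](C)(C)C#C[C@]1(O)CC[C@@H](O)[C@@]12CC[C@](C)(CCC[C@H](C)CCC[C@H](C)CCCC(C)C)O2 | intermediate
16 | (2S,5R,9R)-9-hydroxy-2-methyl-2-[(4R,8R)-4,8,12-trimethyltridecyl]-9-[(trimethylsilyl)ethynyl]-1-oxaspiro[4.4]nonan-6-one | C[Si](C)(C)C#C[C@]1(O)CCC(=O)[C@@]12CC[C@](C)(CCC[C@H](C)CCC[C@H](C)CCCC(C)C)O2 | intermediate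
17 | C6=C7 trimethylsilyl enol ether of 16 with O9 also trimethylsilylated (configuration as in 16) | C[Si](C)(C)C#C[C@]1(O[Si](C)(C)C)CC=C(O[Si](C)(C)C)[C@@]12CC[C@](C)(CCC[C@H](C)CCC[C@H](C)CCCC(C)C)O2 | intermediate
18 | (2S,5R,9R)-2-methyl-2-[(4R,8R)-4,8,12-trimethyltridecyl]-9-[(trimethylsilyl)ethynyl]-9-(trimethylsilyloxy)-1-oxaspiro[4.4]non-7-en-6-one | C[Si](C)(C)C#C[C@]1(O[Si](C)(C)C)C=CC(=O)[C@@]12CC[C@](C)(CCC[C@H](C)CCC[C@H](C)CCCC(C)C)O2 | intermediate
19 | lithium C6=C7 enolate of the 8-methyl ketone (8-methyl anti to the 9-silyloxy group) | [Li+].C[Si](C)(C)C#C[C@]1(O[Si](C)(C)C)[C@H](C)C=C([O-])[C@@]12CC[C@](C)(CCC[C@H](C)CCC[C@H](C)CCCC(C)C)O2 | intermediate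
20 | (2S,5R,7R,8R,9R)-2,7,8-trimethyl-2-[(4R,8R)-4,8,12-trimethyltridecyl]-9-[(trimethylsilyl)ethynyl]-9-(trimethylsilyloxy)-1-oxaspiro[4.4]nonan-6-one | C[Si](C)(C)C#C[C@]1(O[Si](C)(C)C)[C@H](C)[C@@H](C)C(=O)[C@@]12CC[C@](C)(CCC[C@H](C)CCC[C@H](C)CCCC(C)C)O2 | intermediate
21 | C6=C7 trimethylsilyl enol ether of 20 | C[Si](C)(C)C#C[C@]1(O[Si](C)(C)C)[C@H](C)C(C)=C(O[Si](C)(C)C)[C@@]12CC[C@](C)(CCC[C@H](C)CCC[C@H](C)CCCC(C)C)O2 | intermediate
22 | (2S,5R,9R)-2,7,8-trimethyl-2-[(4R,8R)-4,8,12-trimethyltridecyl]-9-[(trimethylsilyl)ethynyl]-9-(trimethylsilyloxy)-1-oxaspiro[4.4]non-7-en-6-one | C[Si](C)(C)C#C[C@]1(O[Si](C)(C)C)C(C)=C(C)C(=O)[C@@]12CC[C@](C)(CCC[C@H](C)CCC[C@H](C)CCCC(C)C)O2 | intermediate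
23 | (2S,5R,9S)-9-ethynyl-9-hydroxy-2,7,8-trimethyl-2-[(4R,8R)-4,8,12-trimethyltridecyl]-1-oxaspiro[4.4]non-7-en-6-one | C#C[C@]1(O)C(C)=C(C)C(=O)[C@@]12CC[C@](C)(CCC[C@H](C)CCC[C@H](C)CCCC(C)C)O2 | intermediate
24 | alpha-tocospiro A, (2S,5R,9S)-9-acetyl-9-hydroxy-2,7,8-trimethyl-2-[(4R,8R)-4,8,12-trimethyltridecyl]-1-oxaspiro[4.4]non-7-en-6-one | CC(=O)[C@]1(O)C(C)=C(C)C(=O)[C@@]12CC[C@](C)(CCC[C@H](C)CCC[C@H](C)CCCC(C)C)O2 | target

**Step count and risks**
Total: 16 steps. Longest linear sequence: 16 steps (phytol 1 to 24; dione 6 is bought).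

The three steps most likely to fail are 10, 14 and 16.

For step 10 the danger is that the acid-activated epoxide opens at the propargylic carbon (6-endo) or undergoes a semipinacol shift instead of the wanted 5-exo opening. The fallback sets out from 13. Dess–Martin oxidation gives the silyl-protected epoxy ketone F1, and buffered HF·pyridine gives the free hydroxy epoxy ketone F2. A base (DBU in toluene, or catalytic KOt-Bu in THF) then drives alkoxide attack on the α-carbon of the α,β-epoxy ketone, the position at which such epoxides normally open, with the same inversion. This returns to the route at ketone 16.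

For step 14 the danger is that the tetrasubstituted silyl enol ether is dehydrogenated sluggishly or gives the exocyclic methylene isomer; the fallback also bypasses the enolate methylation of step 13. It sets out from 18. Me2CuLi with Me3SiCl gives the 8-methyl silyl enol ether F3, and Pd(OAc)2 gives the trisubstituted 8-methyl enone F4. I2/pyridine then gives the 7-iodo enone F5, and Stille methylation (Me4Sn, Pd2(dba)3, AsPh3, CuI, NMP, 60 °C) returns to the route at 22.

For step 16 the danger is Meyer–Schuster or Rupe rearrangement of the tertiary propargylic alcohol under the Lewis-acidic hydration conditions. The fallback sets out from 23. Semihydrogenation (H2, Pd/CaCO3 poisoned with Pb(OAc)2, quinoline, EtOAc) gives the 9-vinyl carbinol F6, and Wacker oxidation (PdCl2, CuCl, O2, DMF/H2O) converts the vinyl group into the methyl ketone, arriving at 24.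

**Further compounds**
F1 | step 10 | (1S,5R)-1-[(3S,7R,11R)-3,7,11,15-tetramethyl-3-(triethylsilyloxy)hexadecyl]-5-[(trimethylsilyl)ethynyl]-6-oxabicyclo[3.1.0]hexan-2-one | C[Si](C)(C)C#C[C@]13CCC(=O)[C@@]1(CC[C@@](C)(O[Si](CC)(CC)CC)CCC[C@H](C)CCC[C@H](C)CCCC(C)C)O3
F2 | step 10 | (1S,5R)-1-[(3S,7R,11R)-3-hydroxy-3,7,11,15-tetramethylhexadecyl]-5-[(trimethylsilyl)ethynyl]-6-oxabicyclo[3.1.0]hexan-2-one | C[Si](C)(C)C#C[C@]13CCC(=O)[C@@]1(CC[C@@](C)(O)CCC[C@H](C)CCC[C@H](C)CCCC(C)C)O3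
F3 | step 14 | C6=C7 trimethylsilyl enol ether of the 8-methyl ketone (8-methyl anti to the 9-silyloxy group; other centres as in 18) | C[Si](C)(C)C#C[C@]1(O[Si](C)(C)C)[C@H](C)C=C(O[Si](C)(C)C)[C@@]12CC[C@](C)(CCC[C@H](C)CCC[C@H](C)CCCC(C)C)O2
F4 | step 14 | (2S,5R,9R)-2,8-dimethyl-2-[(4R,8R)-4,8,12-trimethyltridecyl]-9-[(trimethylsilyl)ethynyl]-9-(trimethylsilyloxy)-1-oxaspiro[4.4]non-7-en-6-one | C[Si](C)(C)C#C[C@]1(O[Si](C)(C)C)C(C)=CC(=O)[C@@]12CC[C@](C)(CCC[C@H](C)CCC[C@H](C)CCCC(C)C)O2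
F5 | step 14 | (2S,5R,9S)-7-iodo-2,8-dimethyl-2-[(4R,8R)-4,8,12-trimethyltridecyl]-9-[(trimethylsilyl)ethynyl]-9-(trimethylsilyloxy)-1-oxaspiro[4.4]non-7-en-6-one | C[Si](C)(C)C#C[C@]1(O[Si](C)(C)C)C(C)=C(I)C(=O)[C@@]12CC[C@](C)(CCC[C@H](C)CCC[C@H](C)CCCC(C)C)O2
F6 | step 16 | (2S,5R,9S)-9-ethenyl-9-hydroxy-2,7,8-trimethyl-2-[(4R,8R)-4,8,12-trimethyltridecyl]-1-oxaspiro[4.4]non-7-en-6-one | C=C[C@]1(O)C(C)=C(C)C(=O)[C@@]12CC[C@](C)(CCC[C@H](C)CCC[C@H](C)CCCC(C)C)O2
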